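## The problem

Compound 22 is a furofuranone lignan in which a γ-butyrolactone (ring A, O–C9(=O)–C8–C8'–C7') and a tetrahydrofuran (ring B, C8–C7–O–C9'–C8') are cis-fused through the C8–C8' bond; lignan numbering is used in the discussion and IUPAC locants in compound names. Ring A carries a guaiacyl group on C7' and ring B a catechol on C7, and the four contiguous stereocentres (7S, 8S, 8'R, 7'S) put both arenes on the convex face, the C7' aryl trans to C9' and the C7 aryl trans to C9. C7' and C8' have no neighbour to lean on and must be set absolutely; the C9' substituent on C8' can then direct C8, and the cis C8/C8' pair fixes the ring fusion and biases C7. The two arenes differ only by one O-methyl group, so each has to enter as its own building block and stay distinguishable to the end. The molecule is fragile in three ways: the C7–O and C7'–O bonds are benzylic and para to oxygen (ionisation and epimerisation in acid, hydrogenolysis on Pd), the catechol is easily oxidised, and before ring B exists the cis C8–H can epimerise and a hydroxymethyl lactone can translactonise in base. What makes the target accessible is that C7 is para to the 4-hydroxyl of the catechol ring and four bonds from the C9' oxygen. A C7 methylene can therefore be oxidised to a para-quinone methide and trapped by the C9' hydroxyl to close ring B, provided the guaiacyl hydroxyl is masked at that moment.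

## Retrosynthesis

**22 from 21.** The two aryl O–CH2Ph bonds are cut last. Benzyl ethers survive the boron enolate, LiOOH, borane, amide bases and DDQ, and they leave under neutral conditions. Aryl silyl ethers would be at risk in the LiOH/H2O2 step, and acetal groups would need acid at the end, which epimerises C7 and C7'. Compound 21 keeps one free phenol, the catechol 4-hydroxyl that drives the key step.

**21 from 19.** The O–C7 bond of ring B is cut. The neighbouring O–C9' cut would need an activated C9' and a separately made C7 carbinol centre, and opening ring A first leaves a tetrasubstituted tetrahydrofuran that is no simpler. The O–C7 cut removes one ring and one stereocentre, needs no leaving group, and leaves the monocyclic lactone 19 with three contiguous centres. The forward reaction passes through quinone methide 20. It must oxidise only the ring with the free para hydroxyl, close 5-exo, and place the aryl group trans to C9.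

**19 from 18 and 17.** The phenol and the primary alcohol of 19 are unmasked together from the aryl TIPS and primary TBS ethers of 18, so one fluoride step serves both. The C8 centre of 18 comes from adding hydrogen across the C7=C8 bond of arylidene lactone 17. Direct benzylation of the lactone enolate would place the benzyl group trans to C9', which cannot give a cis-fused bicycle. Hydrogen delivered anti to C9' leaves the benzyl group cis. The forward step must be face-selective and must spare the benzyl ethers and the benzylic lactone C–O bond.

**17 from 11 and 14.** The C7=C8 bond is cut as an aldol condensation, which divides the molecule into two pieces of similar size. Aldehyde 14 comes from 3,4-dihydroxybenzaldehyde 12 through the 3-O-benzyl ether 13, so the catechol oxygens are differentiated at the very start.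

**11 from 10, 9 and 7.** No skeletal bond is cut here. The silyl ether 11 comes from alcohol 10, the alcohol from paraconic acid 9, and the acid from lactone imide 7, so C9' is carried down from the acyl oxidation level of the auxiliary-bearing carbonyl.

**7 from 5 and 2.** The C7'–C8' bond (aldol) and the O–C9 bond (lactonisation of hydroxy ester 6) are cut. An Evans syn-aldol sets both stereocentres at once, and the syn adduct maps onto the required 7',8'-trans lactone. Imide 5 comes from oxazolidinone 3 and acid chloride 4, and aldehyde 2 from vanillin 1.

## Roads not taken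

Alternative 1: The C8–C8' and O–C7' bonds are cut together, which opens both rings and leads to the acyclic malonate A2. Its central carbon (C8) carries the C7 benzylic ether, and the ether oxygen bears the (E)-cinnamyl unit C9'–C8'=C7'–guaiacyl.
- Forward step: Mn(OAc)3 (trivalent manganese), regenerated at the anode, would oxidise the malonate to its C8 radical. 5-exo cyclisation onto C8'=C7' forms C8–C8', the C7' radical is oxidised to the cation, and an ester carbonyl captures it. The product is A1, the tri-O-benzyl ether of 22 with a methoxycarbonyl group on C8.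
- Merits: two rings, one C–C bond, one C–O bond and three stereocentres form in one step with catalytic manganese. The route is shorter than the adopted one, and that is a real advantage.
- Weak points: the whole absolute configuration rests on the single C7 centre of A2, a β-alkoxy malonate that is hard to make enantiopure and racemises by retro-oxa-Michael cleavage of C7–O once base is present. The dioxygenated styrene and arenes are themselves oxidised at the potentials needed. The relay from C7 to C8' is a 1,3-relationship with modest bias. A1 still needs dealkoxycarbonylation at C8 under hot halide conditions in which C7–O can open again.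
- Comparison: against the shorter route, the adopted plan sets each centre by a step of well-understood sense (auxiliary aldol, anti hydrogenation, closure controlled by the ring fusion) and never exposes an electron-rich styrene to an oxidant.

Alternative 2: Ring A is contracted to a cyclobutanone by removing the oxygen between C9 and C7'. The C9–C8 and C7'–C8' bonds are then cut as a (2+2) cycloaddition, which leaves the 2-aryl-2,5-dihydrofuran A4 and the arylacetamide A5.
- Forward step: Tf2O and a hindered pyridine base convert A5 into its keteniminium ion, which adds to the C8=C8' alkene of A4 anti to the aryl group. Hydrolysis gives cyclobutanone A3 with both aryl groups exo, and a Baeyer–Villiger oxidation with migration of the benzylic C7' would expand it to the lactone.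
- Merits: both C–C bonds of the core and three stereocentres come from one cycloaddition, the α-aryl centre of A3 can equilibrate to the exo position, and the migration proceeds with retention.
- Weak points: the alkene of A4 is almost unpolarised, since C8 and C8' each carry one allylic C–O carbon, so nothing directs C9 to C8 rather than to C8' and both regioisomeric cyclobutanones are expected. The alkene is also deactivated towards an electrophilic keteniminium. The C7–H of A4 is benzylic, allylic and α to oxygen, which invites isomerisation or aromatisation of the dihydrofuran ring. The electron-rich arene of A5 can attack its own keteniminium, the peracid meets three electron-rich arenes, and A4 needs an asymmetric synthesis of its own.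
- Comparison: with regiochemistry enforced this road would be shorter. The adopted plan has no regiochemical question, because each arene arrives as an aldehyde at a carbon that is already defined.

Alternative 3: The O–C7 and C8–C8' bonds of ring B are cut as a (3+2) cycloaddition between racemic vinyl epoxide A7 and arylidene malonate A8.
- Forward step: Pd2(dba)3 (zerovalent palladium) with a chiral bisphosphine opens A7 to a π-allyl-palladium alkoxide. The alkoxide adds to C7 of A8 and the malonate anion closes onto the internal allyl carbon, giving the 2,4-trans tetrahydrofuran A6.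
- Merits: catalytic asymmetric induction from trivial building blocks, ring B with C7 and C8' in one step, and no auxiliary to attach and remove. In the way absolute configuration is introduced this road is better than the adopted one.
- Weak points: A6 has neither ring A nor the guaiacyl group. The vinyl group must be cleaved to the C7' aldehyde, and an aryl metal added with control at C7', where only substrate control next to a quaternary carbon is available and its sense is uncertain. The alkoxide must then lactonise onto the cis ester, and the second ester must be removed under conditions where C7–O, β to the carbonyl, can open by retro-oxa-Michael reaction. The electron-rich A8 is also a sluggish acceptor.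
- Comparison: the step count is comparable. Against the catalytic asymmetry, the adopted plan forms C7', the centre this road leaves to chance, together with C8' in the auxiliary-controlled aldol, and has ring A in place from the third step on.

Key step: step 12

Remark: compounds 1, 3, 4 and 12 and all reagents are taken as commercial.

Step 1
Reactants: 1 vanillin
Product: 2 4-(benzyloxy)-3-methoxybenzaldehyde
Conditions: BnBr, K2CO3, DMF, rt
Reagents that add atoms: benzyl bromide, BrCc1ccccc1
Why: Williamson ether synthesis at the only acidic site; the benzyl ether masks the guaiacyl hydroxyl until the last step, so this ring cannot form a quinone methide in step 12.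

Step 2
Reactants: 3 (S)-4-benzyl-1,3-oxazolidin-2-one; 4 methyl 4-chloro-4-oxobutanoate
Product: 5 methyl 4-[(4S)-4-benzyl-2-oxo-1,3-oxazolidin-3-yl]-4-oxobutanoate
Conditions: n-BuLi, THF, −78 °C; then 4, −78 → 0 °C
Reagents that add atoms: none
Why: N-acylation of the lithiated oxazolidinone by the acid chloride, which is far more electrophilic than the methyl ester at −78 °C.

Step 3
Reactants: 5 succinate imide; 2 4-(benzyloxy)-3-methoxybenzaldehyde
Product: 7 (4S)-4-benzyl-3-{[(2S,3S)-2-[4-(benzyloxy)-3-methoxyphenyl]-5-oxooxolan-3-yl]carbonyl}-1,3-oxazolidin-2-one, via syn-aldol hydroxy ester 6 (not isolated)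
Conditions: Bu2BOTf, i-Pr2NEt, CH2Cl2, −78 → 0 °C; 2, −78 → 0 °C; H2O2, MeOH, pH 7 buffer, 0 °C; then PPTS (cat.), CH2Cl2, rt
Reagents that add atoms: none
Why: Evans syn-aldol reaction: the Z-boron enolate of 5 reacts through a chair transition state on the face away from the benzyl group of the auxiliary, which sets C8' (S) and C7' (S). The syn hydroxy ester 6 then lactonises onto the methyl ester with loss of methanol, and syn maps onto the 7',8'-trans lactone.

Step 4
Reactants: 7 lactone imide
Product: 9 (2S,3S)-2-[4-(benzyloxy)-3-methoxyphenyl]-5-oxooxolane-3-carboxylic acid, via peroxy acid 8 (not isolated)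
Conditions: LiOH, H2O2, THF/H2O, 0 °C; Na2SO3; then 1 M HCl
Reagents that add atoms: hydrogen peroxide, OO
Why: Hydroperoxide cleavage of the N-acyl oxazolidinone at the exocyclic carbonyl gives the peracid, which sulfite reduces to the acid. C8' should not epimerise at 0 °C, and acidification recloses any lactone that has opened.

Step 5
Reactants: 9 paraconic acid
Product: 10 (4R,5S)-5-[4-(benzyloxy)-3-methoxyphenyl]-4-(hydroxymethyl)oxolan-2-one
Conditions: BH3·SMe2, THF, 0 °C → rt; MeOH
Reagents that add atoms: none
Why: Chemoselective borane reduction: the carboxylic acid is reduced through its acyloxyborane much faster than the lactone, and no stereocentre is touched (the descriptor at C8' changes only through the priority rules).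

Step 6
Reactants: 10 hydroxymethyl lactone
Product: 11 (4R,5S)-5-[4-(benzyloxy)-3-methoxyphenyl]-4-{[(tert-butyldimethylsilyl)oxy]methyl}oxolan-2-one
Conditions: TBSCl, imidazole, CH2Cl2, 0 °C → rt
Reagents that add atoms: tert-butyldimethylsilyl chloride, CC(C)(C)[Si](C)(C)Cl
Why: Silylation of the primary alcohol under near-neutral conditions, done at once so that the hydroxymethyl lactone cannot translactonise; the silyl ether is also the bulky group that directs step 10.

Step 7
Reactants: 12 3,4-dihydroxybenzaldehyde
Product: 13 3-(benzyloxy)-4-hydroxybenzaldehyde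
Conditions: NaH (2.2 equiv), DMSO, rt; BnCl (1.0 equiv); then 1 M HCl
Reagents that add atoms: benzyl chloride, ClCc1ccccc1
Why: Regioselective Williamson alkylation of the catechol dianion: the 4-phenoxide is delocalised into the para formyl group, so the 3-phenoxide is the more nucleophilic oxygen and takes the single equivalent of benzyl chloride.

Step 8
Reactants: 13 3-(benzyloxy)-4-hydroxybenzaldehyde
Product: 14 3-(benzyloxy)-4-[(triisopropylsilyl)oxy]benzaldehyde
Conditions: TIPSCl, imidazole, DMF, rt
Reagents that add atoms: triisopropylsilyl chloride, CC(C)[Si](Cl)(C(C)C)C(C)C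
Why: Silylation of the phenol; the hindered silyl group should survive the basic condensation in step 9 and later leaves together with the primary silyl ether.

Step 9
Reactants: 11 silyl ether lactone; 14 aryl aldehyde
Product: 17 (3E,4R,5S)-5-[4-(benzyloxy)-3-methoxyphenyl]-3-{3-(benzyloxy)-4-[(triisopropylsilyl)oxy]benzylidene}-4-{[(tert-butyldimethylsilyl)oxy]methyl}oxolan-2-one, via lithium aldolate 15 (not isolated), via aldol acetate 16 (not isolated)
Conditions: LiN(SiMe3)2, THF, −78 °C; 14; Ac2O, −78 °C → rt; DBU, rt
Reagents that add atoms: none
Why: Aldol condensation: the lithium enolate of 11 adds to 14, aldolate 15 is acetylated in the flask, and DBU eliminates acetic acid from 16 by an E1cB path to the conjugated (E)-alkene. The C7 and C8 centres of 15 and 16 are lost again, so their mixture is of no consequence.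

Step 10
Reactants: 17 arylidene lactone
Product: 18 (3R,4R,5S)-5-[4-(benzyloxy)-3-methoxyphenyl]-3-{3-(benzyloxy)-4-[(triisopropylsilyl)oxy]benzyl}-4-{[(tert-butyldimethylsilyl)oxy]methyl}oxolan-2-one
Conditions: H2 (1 atm), 10% Pd/C, 2,2'-bipyridyl, EtOAc/MeOH, rt
Reagents that add atoms: none
Why: Heterogeneous hydrogenation with syn delivery of hydrogen to the alkene face opposite the CH2OTBS group on C8', which allylic strain with the (E)-aryl group pushes into a pseudoaxial, face-blocking position; the new C8–H is therefore trans and the benzyl group cis to C9' (C8 = R). The nitrogen-base poison suppresses hydrogenolysis of the aryl benzyl ethers and of the benzylic lactone C–O bond, a known selectivity of amine-modified Pd/C.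

Step 11
Reactants: 18 cis-benzyl lactone
Product: 19 (3R,4R,5S)-5-[4-(benzyloxy)-3-methoxyphenyl]-3-[3-(benzyloxy)-4-hydroxybenzyl]-4-(hydroxymethyl)oxolan-2-one
Conditions: Bu4NF, AcOH, THF, 0 °C → rt
Reagents that add atoms: none
Why: Fluoride-mediated desilylation removes the aryl TIPS and the primary TBS ether together; acetic acid buffers the phenoxide and alkoxide so that the cis C8 centre does not epimerise and the hydroxymethyl lactone does not translactonise.

Step 12
Reactants: 19 phenol alcohol lactone
Product: 21 (3S,3aR,6S,6aS)-6-[3-(benzyloxy)-4-hydroxyphenyl]-3-[4-(benzyloxy)-3-methoxyphenyl]tetrahydro-1H,3H-furo[3,4-c]furan-1-one, via para-quinone methide 20 (not isolated)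
Conditions: DDQ (1.05 equiv), 4 Å MS, CH2Cl2, 0 °C → rt
Reagents that add atoms: none
Why: DDQ takes a hydride from the C7 methylene of the free 4-hydroxybenzyl group (charge-transfer complex, then loss of the phenolic proton) and gives para-quinone methide 20, a flat electrophile whose exocyclic carbon is C7. The closest known reaction type is the DDQ or Ag2O oxidation of 4-alkylphenols to quinone methides with intramolecular capture by an alcohol, as in the oxidative cyclisation of dibenzylbutanediol lignans to 7,9'-epoxylignans. Ring B closes by 5-exo-trig addition of the C9' hydroxyl to C7 (the C7=C1 double bond of 20 stays outside the new ring), and rearomatisation to the phenol makes the addition downhill. The new C7 centre is controlled by C8: in the envelope transition state the cyclohexadienone ring turns away from the C8–C9 bond and the lactone carbonyl, so the aryl group ends up trans to C9 on the convex face of the cis-fused bicycle. A para-hydroxybenzyl ether can re-ionise under the mildly acidic conditions left by the reduced quinone, so any endo isomer should drain into this more stable exo isomer. The step needs selectivity between the two electron-rich rings and between C7 and C7'; only the catechol-derived ring has a free para hydroxyl, the guaiacyl oxygen is a benzyl ether, and C7' carries an acyloxy group, so hydride loss there is far slower. It also needs cyclisation to outrun tautomerisation of 20 to the conjugated arylidene lactone, which the cis placement of the CH2OH group next to C7 secures, and one equivalent of oxidant at 0 °C limits a second oxidation of 21.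

Step 13
Reactants: 21 dibenzyl ether of the target
Product: 22 (3S,3aR,6S,6aS)-6-(3,4-dihydroxyphenyl)-3-(4-hydroxy-3-methoxyphenyl)tetrahydro-1H,3H-furo[3,4-c]furan-1-one
Conditions: H2 (1 atm), 10% Pd/C, EtOAc, rt
Reagents that add atoms: none
Why: Hydrogenolysis of the two aryl benzyl ethers, which cleave much faster on Pd than the ring benzylic C–O bonds, so the reaction is stopped as soon as the ethers are gone. The neutral medium leaves C7 and C7' unepimerised and keeps the catechol away from base and oxidant.

## Compound list

1 | vanillin (4-hydroxy-3-methoxybenzaldehyde) | COc1cc(C=O)ccc1O | starting material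
2 | 4-(benzyloxy)-3-methoxybenzaldehyde | COc1cc(C=O)ccc1OCc1ccccc1 | intermediate
3 | (S)-4-benzyl-1,3-oxazolidin-2-one | O=C1N[C@@H](Cc2ccccc2)CO1 | starting material
4 | methyl 4-chloro-4-oxobutanoate | COC(=O)CCC(Cl)=O | starting material
5 | methyl 4-[(4S)-4-benzyl-2-oxo-1,3-oxazolidin-3-yl]-4-oxobutanoate | COC(=O)CCC(=O)N1[C@@H](Cc2ccccc2)COC1=O | intermediate
6 | methyl (3S)-4-[(4S)-4-benzyl-2-oxo-1,3-oxazolidin-3-yl]-3-{(S)-[4-(benzyloxy)-3-methoxyphenyl](hydroxy)methyl}-4-oxobutanoate (syn-aldol hydroxy ester, not isolated) | COC(=O)C[C@@H]([C@H](O)c1ccc(OCc2ccccc2)c(OC)c1)C(=O)N1[C@@H](Cc2ccccc2)COC1=O | intermediate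
7 | (4S)-4-benzyl-3-{[(2S,3S)-2-[4-(benzyloxy)-3-methoxyphenyl]-5-oxooxolan-3-yl]carbonyl}-1,3-oxazolidin-2-one (trans lactone imide) | O=C1C[C@H](C(=O)N2[C@@H](Cc3ccccc3)COC2=O)[C@@H](c2ccc(OCc3ccccc3)c(OC)c2)O1 | intermediate
8 | (2S,3S)-2-[4-(benzyloxy)-3-methoxyphenyl]-5-oxooxolane-3-carboperoxoic acid (not isolated) | O=C1C[C@H](C(=O)OO)[C@@H](c2ccc(OCc3ccccc3)c(OC)c2)O1 | intermediate
9 | (2S,3S)-2-[4-(benzyloxy)-3-methoxyphenyl]-5-oxooxolane-3-carboxylic acid (trans paraconic acid) | O=C1C[C@H](C(=O)O)[C@@H](c2ccc(OCc3ccccc3)c(OC)c2)O1 | intermediate
10 | (4R,5S)-5-[4-(benzyloxy)-3-methoxyphenyl]-4-(hydroxymethyl)oxolan-2-one | O=C1C[C@H](CO)[C@@H](c2ccc(OCc3ccccc3)c(OC)c2)O1 | intermediate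
11 | (4R,5S)-5-[4-(benzyloxy)-3-methoxyphenyl]-4-{[(tert-butyldimethylsilyl)oxy]methyl}oxolan-2-one | O=C1C[C@H](CO[Si](C)(C)C(C)(C)C)[C@@H](c2ccc(OCc3ccccc3)c(OC)c2)O1 | intermediate
12 | 3,4-dihydroxybenzaldehyde | O=Cc1ccc(O)c(O)c1 | starting material
13 | 3-(benzyloxy)-4-hydroxybenzaldehyde | O=Cc1ccc(O)c(OCc2ccccc2)c1 | intermediate
14 | 3-(benzyloxy)-4-[(triisopropylsilyl)oxy]benzaldehyde | O=Cc1ccc(O[Si](C(C)C)(C(C)C)C(C)C)c(OCc2ccccc2)c1 | intermediate
15 | lithium {3-(benzyloxy)-4-[(triisopropylsilyl)oxy]phenyl}[(4R,5S)-5-[4-(benzyloxy)-3-methoxyphenyl]-4-{[(tert-butyldimethylsilyl)oxy]methyl}-2-oxooxolan-3-yl]methanolate, mixture at the two new centres (not isolated) | O=C1O[C@H](c2ccc(OCc3ccccc3)c(OC)c2)[C@@H](CO[Si](C)(C)C(C)(C)C)C1C([O-])c1ccc(O[Si](C(C)C)(C(C)C)C(C)C)c(OCc2ccccc2)c1.[Li+] | intermediate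
16 | {3-(benzyloxy)-4-[(triisopropylsilyl)oxy]phenyl}[(4R,5S)-5-[4-(benzyloxy)-3-methoxyphenyl]-4-{[(tert-butyldimethylsilyl)oxy]methyl}-2-oxooxolan-3-yl]methyl acetate, mixture at the two new centres (not isolated) | O=C1O[C@H](c2ccc(OCc3ccccc3)c(OC)c2)[C@@H](CO[Si](C)(C)C(C)(C)C)C1C(OC(C)=O)c1ccc(O[Si](C(C)C)(C(C)C)C(C)C)c(OCc2ccccc2)c1 | intermediate
17 | (3E,4R,5S)-5-[4-(benzyloxy)-3-methoxyphenyl]-3-{3-(benzyloxy)-4-[(triisopropylsilyl)oxy]benzylidene}-4-{[(tert-butyldimethylsilyl)oxy]methyl}oxolan-2-one | O=C1O[C@H](c2ccc(OCc3ccccc3)c(OC)c2)[C@@H](CO[Si](C)(C)C(C)(C)C)/C1=C\c1ccc(O[Si](C(C)C)(C(C)C)C(C)C)c(OCc2ccccc2)c1 | intermediate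
18 | (3R,4R,5S)-5-[4-(benzyloxy)-3-methoxyphenyl]-3-{3-(benzyloxy)-4-[(triisopropylsilyl)oxy]benzyl}-4-{[(tert-butyldimethylsilyl)oxy]methyl}oxolan-2-one | O=C1O[C@H](c2ccc(OCc3ccccc3)c(OC)c2)[C@@H](CO[Si](C)(C)C(C)(C)C)[C@H]1Cc1ccc(O[Si](C(C)C)(C(C)C)C(C)C)c(OCc2ccccc2)c1 | intermediate
19 | (3R,4R,5S)-5-[4-(benzyloxy)-3-methoxyphenyl]-3-[3-(benzyloxy)-4-hydroxybenzyl]-4-(hydroxymethyl)oxolan-2-one | O=C1O[C@H](c2ccc(OCc3ccccc3)c(OC)c2)[C@@H](CO)[C@H]1Cc1ccc(O)c(OCc2ccccc2)c1 | intermediate
20 | (3R,4R,5S)-5-[4-(benzyloxy)-3-methoxyphenyl]-3-{[3-(benzyloxy)-4-oxocyclohexa-2,5-dien-1-ylidene]methyl}-4-(hydroxymethyl)oxolan-2-one (para-quinone methide, not isolated) | O=C1O[C@H](c2ccc(OCc3ccccc3)c(OC)c2)[C@@H](CO)[C@H]1C=C1C=CC(=O)C(OCc2ccccc2)=C1 | intermediate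
21 | (3S,3aR,6S,6aS)-6-[3-(benzyloxy)-4-hydroxyphenyl]-3-[4-(benzyloxy)-3-methoxyphenyl]tetrahydro-1H,3H-furo[3,4-c]furan-1-one | O=C1O[C@H](c3ccc(OCc4ccccc4)c(OC)c3)[C@H]2CO[C@H](c3ccc(O)c(OCc4ccccc4)c3)[C@@H]12 | intermediate
22 | (3S,3aR,6S,6aS)-6-(3,4-dihydroxyphenyl)-3-(4-hydroxy-3-methoxyphenyl)tetrahydro-1H,3H-furo[3,4-c]furan-1-one (CNP0268159.1) | COc1cc([C@H]2OC(=O)[C@H]3[C@@H]2CO[C@@H]3c2ccc(O)c(O)c2)ccc1O | target

## Step count and least certain steps

Total: 13 steps. Longest linear sequence: 10 steps (steps 2, 3, 4, 5, 6, 9, 10, 11, 12, 13 from 3 and 4; the line from 1 through step 1 has the same length).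

**Step 12 (key step).** Three processes could spoil it. Quinone methide 20 could tautomerise to the conjugated 4-hydroxyarylidene lactone, which erases C8 and cannot close because addition to that alkene would be 5-endo. The product could be oxidised a second time at C7, since 21 is still a para-hydroxybenzyl ether. The hydroxyl could also add to the wrong face of C7 and give the endo aryl isomer. The fallback sets out from 19 and separates oxidation from ring closure. DDQ in MeOH/CH2Cl2 at 0 °C lets the solvent trap 20 at once and gives (3S,4R,5S)-5-[4-(benzyloxy)-3-methoxyphenyl]-3-{[3-(benzyloxy)-4-hydroxyphenyl](methoxy)methyl}-4-(hydroxymethyl)oxolan-2-one F1 as a mixture at C7. Catalytic camphorsulfonic acid in CH2Cl2 (0 °C → rt) then ionises this para-hydroxybenzyl methyl ether, the C9' hydroxyl closes ring B under thermodynamic control with loss of methanol, and the route is rejoined at 21.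

**Step 10.** The poisoned catalyst may be too sluggish for a hindered trisubstituted alkene. If the poison is weakened to gain activity, the benzyl ethers or the benzylic lactone C–O bond may be lost. Facial selectivity may also erode, because the C7' aryl group lies on the face from which hydrogen must come. The fallback sets out from 17 and replaces surface hydrogenation by conjugate reduction with copper hydride, generated from Cu(OAc)2·H2O, 1,2-bis(diphenylphosphino)benzene and (Me2HSi)2O in toluene containing t-BuOH. Hydride adds to C7, and the copper enolate is protonated kinetically by t-BuOH on the face opposite the CH2OTBS group, which returns to 18 without Pd or hydrogen gas. This fallback makes no new isolable compound (F0).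

**Step 13.** Over-reduction is the danger: hydrogenolysis of the C7–O or C7'–O bond once the benzyl ethers have gone, because both bonds are benzylic and para to a free phenol in 22. The fallback sets out from 21 and removes the benzyl groups without hydrogen, using BCl3 with pentamethylbenzene as benzyl cation scavenger in CH2Cl2 at −78 °C, and arrives at 22. Should the Lewis acid ionise a ring benzylic bond, reclosure favours the exo aryl arrangement that the target already has. This fallback makes no new isolable compound (F0).

**Step 9.** Retro-aldol cleavage of 15 on warming, incomplete elimination from 16, or loss of the phenolic silyl group under the basic conditions would lower the efficiency; the alkene geometry matters little, since both isomers give 18. The fallback sets out from 11 and changes the olefination. The lithium enolate (LiN(i-Pr)2, 2 equiv) is phosphorylated with ClP(O)(OEt)2, and the excess base induces the 1,3 oxygen-to-carbon phosphorus shift to diethyl [(4R,5S)-5-[4-(benzyloxy)-3-methoxyphenyl]-4-{[(tert-butyldimethylsilyl)oxy]methyl}-2-oxooxolan-3-yl]phosphonate F2. Horner–Wadsworth–Emmons reaction of F2 with 14 (NaH, THF) then gives 17 directly.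

## Further compounds

F1 | step 12 | (3S,4R,5S)-5-[4-(benzyloxy)-3-methoxyphenyl]-3-{[3-(benzyloxy)-4-hydroxyphenyl](methoxy)methyl}-4-(hydroxymethyl)oxolan-2-one, mixture at the methoxy-bearing carbon | O=C1O[C@H](c2ccc(OCc3ccccc3)c(OC)c2)[C@@H](CO)[C@H]1C(OC)c1ccc(O)c(OCc2ccccc2)c1
F2 | step 9 | diethyl [(4R,5S)-5-[4-(benzyloxy)-3-methoxyphenyl]-4-{[(tert-butyldimethylsilyl)oxy]methyl}-2-oxooxolan-3-yl]phosphonate, mixture at C3 | O=C1O[C@H](c2ccc(OCc3ccccc3)c(OC)c2)[C@@H](CO[Si](C)(C)C(C)(C)C)C1P(=O)(OCC)OCC
F0 | step 10 | none | none
F0 | step 13 | none | none
A1 | alternative 1 | methyl 6-[3,4-bis(benzyloxy)phenyl]-3-[4-(benzyloxy)-3-methoxyphenyl]-1-oxotetrahydro-1H,3H-furo[3,4-c]furan-6a-carboxylate, core configured as in 22 | O=C1O[C@H](c3ccc(OCc4ccccc4)c(OC)c3)[C@H]2CO[C@H](c3ccc(OCc4ccccc4)c(OCc4ccccc4)c3)[C@@]12C(=O)OC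
A2 | alternative 1 | dimethyl 2-{(S)-[3,4-bis(benzyloxy)phenyl]{[(E)-3-[4-(benzyloxy)-3-methoxyphenyl]prop-2-en-1-yl]oxy}methyl}malonate | COC(=O)C(C(=O)OC)[C@H](OC/C=C/c1ccc(OCc2ccccc2)c(OC)c1)c1ccc(OCc2ccccc2)c(OCc2ccccc2)c1
A3 | alternative 2 | 4-[3,4-bis(benzyloxy)phenyl]-7-[4-(benzyloxy)-3-methoxyphenyl]-3-oxabicyclo[3.2.0]heptan-6-one, cis-fused, both aryl groups exo | O=C1[C@H](c3ccc(OCc4ccccc4)c(OC)c3)[C@H]2CO[C@H](c3ccc(OCc4ccccc4)c(OCc4ccccc4)c3)[C@@H]12
A4 | alternative 2 | (S)-2-[3,4-bis(benzyloxy)phenyl]-2,5-dihydrofuran | C1=C[C@@H](c2ccc(OCc3ccccc3)c(OCc3ccccc3)c2)OC1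
A5 | alternative 2 | 2-[4-(benzyloxy)-3-methoxyphenyl]-N,N-dimethylacetamide | CN(C)C(=O)Cc1ccc(OCc2ccccc2)c(OC)c1
A6 | alternative 3 | dimethyl 2-[3,4-bis(benzyloxy)phenyl]-4-vinyloxolane-3,3-dicarboxylate, 2,4-trans | C=C[C@H]1CO[C@H](c2ccc(OCc3ccccc3)c(OCc3ccccc3)c2)C1(C(=O)OC)C(=O)OC
A7 | alternative 3 | 2-vinyloxirane, racemic | C=CC1CO1
A8 | alternative 3 | dimethyl 2-[3,4-bis(benzyloxy)benzylidene]malonate | COC(=O)C(=Cc1ccc(OCc2ccccc2)c(OCc2ccccc2)c1)C(=O)OC
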